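The five phenols are unmasked last (benzyl ethers, hydrogenolysis), and the C3 ester is cut (Steglich) to 5,7,3',4'-tetra-O-benzyl-(−)-epicatechin and 4-O-benzylsyringic acid.
Ring C is the only ring that is built; rings A and B and the syringoyl ring are bought as arenes. It is closed at O1–C8a by in-plane addition of the C2 alkoxide to a C8≡C8a aryne of ring A, in the same flask in which ring B is joined to C2.
Enabling feature: C8a lies meta to both ring A oxygens (on C5 and C7) and cannot be functionalised directly, but its neighbour C8 is ortho/para to them. A C8–Br next to C8a–H is a latent aryne, the C7 oxygen polarises it for attack at C8a, and the oxygen on C2 is placed for a six-membered ring.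
Symmetric 4,6-dibromoresorcinol delivers ring A. One bromine becomes the C4a nucleophile that opens methyl (R)-glycidate (C4–C4a bond, C3 from the chiral pool); the other is the traceless aryne trigger on C8.
C2 is set from C3 by chelation. The closure breaks no bond at C2 or C3, so the syn-1,2-dioxygenated chain maps directly onto the 2,3-cis (2R,3R) flavan.
Key step: step 5

Remark: the flavan numbering of the target (O1, C2, C3, C4, C4a, C5 to C8, C8a; ring A = benzo ring, ring C = pyran ring, ring B = aryl group on C2) is used for the same atoms in all earlier compounds.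

Step 1
Reactants: 1 4,6-dibromoresorcinol
Product: 2 1,5-dibromo-2,4-bis(benzyloxy)benzene
Conditions: BnBr (2.3 equiv), K2CO3, DMF, 60 °C
Reagents that add atoms: benzyl bromide, BrCc1ccccc1
Why: Double Williamson ether synthesis on the two acidic phenols, with benzyl chosen because it withstands the organometallic steps and is removed in the last step without touching methyl ethers or the ester.

Step 2
Reactants: 2 1,5-dibromo-2,4-bis(benzyloxy)benzene; 3 methyl (2R)-oxirane-2-carboxylate (methyl (R)-glycidate)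
Product: 6 methyl (2R)-3-[2,4-bis(benzyloxy)-5-bromophenyl]-2-hydroxypropanoate, via ring A aryllithium 4 (not isolated), via ring A arylmagnesium bromide 5 (not isolated)
Conditions: n-BuLi (1.0 equiv), THF, −78 °C; MgBr2·OEt2, −78 to −30 °C; CuBr·SMe2 (10 mol %), 3, −30 to 0 °C; aq. NH4Cl
Reagents that add atoms: none
Why: Bromine–lithium exchange on the symmetric dibromide can give only one aryllithium, and after transmetalation the copper-catalysed Grignard opening of the glycidic ester is an SN2 attack at the unsubstituted epoxide carbon (C4), so the C3–O bond and its R configuration from the chiral pool stay untouched while the second bromine (on C8, meta to the metal and thus not prone to elimination) is kept.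

Step 3
Reactants: 6 methyl (2R)-3-[2,4-bis(benzyloxy)-5-bromophenyl]-2-hydroxypropanoate
Product: 7 methyl (2R)-3-[2,4-bis(benzyloxy)-5-bromophenyl]-2-(methoxymethoxy)propanoate
Conditions: MOMCl, i-Pr2NEt, CH2Cl2, 0 °C to rt
Reagents that add atoms: chloromethyl methyl ether, COCCl
Why: O-alkylation of the secondary alcohol under amine base (acetal protection) keeps the C3 oxygen from ever acting as an alkoxide and supplies the chelating ether needed in step 5, without involving the stereocentre.

Step 4
Reactants: 7 methyl (2R)-3-[2,4-bis(benzyloxy)-5-bromophenyl]-2-(methoxymethoxy)propanoate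
Product: 8 (2R)-3-[2,4-bis(benzyloxy)-5-bromophenyl]-2-(methoxymethoxy)propanal
Conditions: i-Bu2AlH (1.1 equiv), toluene, −78 °C; aq. potassium sodium tartrate
Reagents that add atoms: none
Why: Partial reduction of an α-alkoxy ester with i-Bu2AlH at low temperature stops at the chelated aluminium hemiacetal, which releases the aldehyde only on work-up, and the crude aldehyde is used at once so that C3 should not epimerise.

Step 5
Reactants: 8 (2R)-3-[2,4-bis(benzyloxy)-5-bromophenyl]-2-(methoxymethoxy)propanal; 9 4-bromo-1,2-bis(benzyloxy)benzene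
Product: 14 (2R,3R)-5,7-bis(benzyloxy)-2-[3,4-bis(benzyloxy)phenyl]-3-(methoxymethoxy)chromane, via ring B arylmagnesium bromide 10 (not isolated), via syn bromomagnesium alkoxide 11 (not isolated), via aryne bromomagnesium alkoxide 12 (not isolated), via C8 arylmagnesium bromide 13 (not isolated)
Conditions: 9, Mg, THF, 40 °C; then 8, toluene, −78 °C; then lithium 2,2,6,6-tetramethylpiperidide (5 equiv, preformed from 2,2,6,6-tetramethylpiperidine and n-BuLi), THF, −78 to 0 °C; aq. NH4Cl
Reagents that add atoms: none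
Why: Arylmagnesium bromide 10 adds to aldehyde 8 through the five-membered magnesium chelate between the aldehyde oxygen and the C3 acetal oxygen, so the aryl group enters from the face that carries H and not C4 and sets C2 as R, syn to C3, in alkoxide 11 (chelation-controlled Grignard addition, the new stereocentre being controlled by C3). The excess lithium amide, guided by the side-chain oxygens, then removes HBr across C8a–H and C8–Br, and because the other neighbour of the bromine (C7) carries a benzyloxy group only the C8≡C8a aryne 12 can form (base-induced aryne generation as practised on 1-bromo-2,4-dialkoxybenzenes). The C2 alkoxide adds in the plane of ring A to C8a and closes ring C in the 6-exo-dig mode (intramolecular alkoxide capture of an aryne, the known aryne route to chromanes), and the C8 carbanion 13, stabilised by the adjacent C7 oxygen, takes a proton from the amine or at the quench, so the bromine leaves no trace. Site selectivity on the aryne is secured twice, by the tether, which can reach only C8a, and by the inductive pull of the C7 oxygen, which directs nucleophiles to the aryne carbon remote from it. Ring-size selectivity (chromane and not 2,3-dihydrobenzofuran) is secured by the MOM group, which keeps the C3 oxygen from ever being an alkoxide, and since no bond to C2 or C3 is broken the syn chain becomes the 2,3-cis flavan. A halogen dance of the lithiated bromide would only exchange the places of metal and bromine on C8a and C8 and lead to the same aryne, and metalation at C6 is reversed at the quench.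

Step 6
Reactants: 14 (2R,3R)-5,7-bis(benzyloxy)-2-[3,4-bis(benzyloxy)phenyl]-3-(methoxymethoxy)chromane
Product: 15 (2R,3R)-5,7-bis(benzyloxy)-2-[3,4-bis(benzyloxy)phenyl]chroman-3-ol (5,7,3',4'-tetra-O-benzyl-(−)-epicatechin)
Conditions: conc. HCl (cat.), MeOH–THF, 40 °C
Reagents that add atoms: none
Why: Acid-catalysed transacetalisation to methanol removes the aliphatic MOM group as dimethoxymethane at an acidity that should leave the benzyl ethers and the O1–C2 bond, and therefore both stereocentres, untouched.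

Step 7
Reactants: 16 syringic acid (4-hydroxy-3,5-dimethoxybenzoic acid)
Product: 18 4-(benzyloxy)-3,5-dimethoxybenzoic acid, via benzyl ester 17 (not isolated)
Conditions: BnBr (2.3 equiv), K2CO3, DMF, 60 °C; then NaOH, MeOH–H2O, 70 °C; HCl
Reagents that add atoms: benzyl bromide, BrCc1ccccc1; sodium hydroxide, [Na+].[OH-]
Why: Exhaustive benzylation (Williamson ether synthesis and carboxylate alkylation) followed by saponification of the benzyl ester leaves the phenol masked, so that only the carboxyl group can react in step 8.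

Step 8
Reactants: 15 5,7,3',4'-tetra-O-benzyl-(−)-epicatechin; 18 4-(benzyloxy)-3,5-dimethoxybenzoic acid
Product: 19 (2R,3R)-5,7-bis(benzyloxy)-2-[3,4-bis(benzyloxy)phenyl]chroman-3-yl 4-(benzyloxy)-3,5-dimethoxybenzoate
Conditions: DCC, DMAP (cat.), CH2Cl2, 0 °C to rt
Reagents that add atoms: none
Why: Steglich esterification acylates the single free (axial) C3 hydroxyl at oxygen with retention, which is the usual way to make 3-O-aroyl derivatives of benzylated flavan-3-ols.

Step 9
Reactants: 19 (2R,3R)-5,7-bis(benzyloxy)-2-[3,4-bis(benzyloxy)phenyl]chroman-3-yl 4-(benzyloxy)-3,5-dimethoxybenzoate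
Product: 20 (2R,3R)-2-(3,4-dihydroxyphenyl)-5,7-dihydroxychroman-3-yl 4-hydroxy-3,5-dimethoxybenzoate (CNP0128506.1)
Conditions: H2 (1 atm), Pd(OH)2/C, THF–MeOH, rt
Reagents that add atoms: none
Why: Catalytic hydrogenolysis cleaves all five O-benzyl groups under neutral conditions that spare the aryl methyl ethers, the ester and, by close analogy with benzylated flavan-3-ol esters, the cyclic O1–C2 ether, so no stereocentre is touched.

Compound list
1 | 4,6-dibromoresorcinol | Oc1cc(O)c(Br)cc1Br | starting material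
2 | 1,5-dibromo-2,4-bis(benzyloxy)benzene | Brc1cc(Br)c(OCc2ccccc2)cc1OCc1ccccc1 | intermediate
3 | methyl (2R)-oxirane-2-carboxylate | COC(=O)[C@H]1CO1 | starting material
4 | [2,4-bis(benzyloxy)-5-bromophenyl]lithium | [Li]c1cc(Br)c(OCc2ccccc2)cc1OCc1ccccc1 | intermediate
5 | [2,4-bis(benzyloxy)-5-bromophenyl]magnesium bromide | Br[Mg]c1cc(Br)c(OCc2ccccc2)cc1OCc1ccccc1 | intermediate
6 | methyl (2R)-3-[2,4-bis(benzyloxy)-5-bromophenyl]-2-hydroxypropanoate | COC(=O)[C@H](O)Cc1cc(Br)c(OCc2ccccc2)cc1OCc1ccccc1 | intermediate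
7 | methyl (2R)-3-[2,4-bis(benzyloxy)-5-bromophenyl]-2-(methoxymethoxy)propanoate | COCO[C@H](Cc1cc(Br)c(OCc2ccccc2)cc1OCc1ccccc1)C(=O)OC | intermediate
8 | (2R)-3-[2,4-bis(benzyloxy)-5-bromophenyl]-2-(methoxymethoxy)propanal | COCO[C@H](Cc1cc(Br)c(OCc2ccccc2)cc1OCc1ccccc1)C=O | intermediate
9 | 4-bromo-1,2-bis(benzyloxy)benzene | Brc1ccc(OCc2ccccc2)c(OCc2ccccc2)c1 | starting material
10 | [3,4-bis(benzyloxy)phenyl]magnesium bromide | Br[Mg]c1ccc(OCc2ccccc2)c(OCc2ccccc2)c1 | intermediate
11 | bromomagnesium (1R,2R)-1-[3,4-bis(benzyloxy)phenyl]-3-[2,4-bis(benzyloxy)-5-bromophenyl]-2-(methoxymethoxy)propan-1-olate | COCO[C@H](Cc1cc(Br)c(OCc2ccccc2)cc1OCc1ccccc1)[C@H](O[Mg]Br)c1ccc(OCc2ccccc2)c(OCc2ccccc2)c1 | intermediate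
12 | C8≡C8a aryne of 11 (bromomagnesium alkoxide of the 3,5-bis(benzyloxy)-6-alkylbenzyne) | COCO[C@H](CC1=C(OCc2ccccc2)C=C(OCc2ccccc2)C#C1)[C@H](O[Mg]Br)c1ccc(OCc2ccccc2)c(OCc2ccccc2)c1 | intermediate
13 | {(2R,3R)-5,7-bis(benzyloxy)-2-[3,4-bis(benzyloxy)phenyl]-3-(methoxymethoxy)chroman-8-yl}magnesium bromide | COCO[C@@H]1Cc2c(OCc3ccccc3)cc(OCc3ccccc3)c([Mg]Br)c2O[C@@H]1c1ccc(OCc2ccccc2)c(OCc2ccccc2)c1 | intermediate
14 | (2R,3R)-5,7-bis(benzyloxy)-2-[3,4-bis(benzyloxy)phenyl]-3-(methoxymethoxy)chromane | COCO[C@@H]1Cc2c(OCc3ccccc3)cc(OCc3ccccc3)cc2O[C@@H]1c1ccc(OCc2ccccc2)c(OCc2ccccc2)c1 | intermediate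
15 | (2R,3R)-5,7-bis(benzyloxy)-2-[3,4-bis(benzyloxy)phenyl]chroman-3-ol | O[C@@H]1Cc2c(OCc3ccccc3)cc(OCc3ccccc3)cc2O[C@@H]1c1ccc(OCc2ccccc2)c(OCc2ccccc2)c1 | intermediate
16 | syringic acid | COc1cc(C(=O)O)cc(OC)c1O | starting material
17 | benzyl 4-(benzyloxy)-3,5-dimethoxybenzoate | COc1cc(C(=O)OCc2ccccc2)cc(OC)c1OCc1ccccc1 | intermediate
18 | 4-(benzyloxy)-3,5-dimethoxybenzoic acid | COc1cc(C(=O)O)cc(OC)c1OCc1ccccc1 | intermediate
19 | (2R,3R)-5,7-bis(benzyloxy)-2-[3,4-bis(benzyloxy)phenyl]chroman-3-yl 4-(benzyloxy)-3,5-dimethoxybenzoate | COc1cc(C(=O)O[C@@H]2Cc3c(OCc4ccccc4)cc(OCc4ccccc4)cc3O[C@@H]2c2ccc(OCc3ccccc3)c(OCc3ccccc3)c2)cc(OC)c1OCc1ccccc1 | intermediate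
20 | (2R,3R)-2-(3,4-dihydroxyphenyl)-5,7-dihydroxychroman-3-yl 4-hydroxy-3,5-dimethoxybenzoate | COc1cc(C(=O)O[C@@H]2Cc3c(O)cc(O)cc3O[C@@H]2c2ccc(O)c(O)c2)cc(OC)c1O | target

Total step count: 9. Longest linear sequence: 8 steps (steps 1, 2, 3, 4, 5, 6, 8 and 9).

The three steps most likely to fail:

First, step 5.
- What may go wrong:
  - The dehydrobromination may stall, because C8a–H is flanked by C4 and by bromine and the magnesium salts tame the lithium amide.
  - Metalation of the benzylic O–CH2 groups, or addition of surplus 10 to the aryne, may compete.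
  - THF may erode the facial selectivity of the addition.
- Fallback: it sets out from 3 and comes back at 14. It puts the halogen on C8a itself and separates the events.
  - Commercial 1,3-bis(benzyloxy)-5-bromobenzene is iodinated with N-iodosuccinimide next to the bromine to give 1,5-bis(benzyloxy)-3-bromo-2-iodobenzene F1.
  - Selective iodine–magnesium exchange (i-PrMgCl, THF, −40 °C) and CuBr·SMe2-catalysed opening of 3 give methyl (2R)-3-[2,4-bis(benzyloxy)-6-bromophenyl]-2-hydroxypropanoate F2.
  - MOMCl and i-Pr2NEt give methyl (2R)-3-[2,4-bis(benzyloxy)-6-bromophenyl]-2-(methoxymethoxy)propanoate F3.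
  - i-Bu2AlH gives (2R)-3-[2,4-bis(benzyloxy)-6-bromophenyl]-2-(methoxymethoxy)propanal F4.
  - Chelation-controlled addition of 10, with isolation and purification, gives (1R,2R)-1-[3,4-bis(benzyloxy)phenyl]-3-[2,4-bis(benzyloxy)-6-bromophenyl]-2-(methoxymethoxy)propan-1-ol F5.
  - Palladium-catalysed intramolecular aryl ether formation (Buchwald–Hartwig etherification; Pd(OAc)2, 2-(di-tert-butylphosphino)-1,1'-binaphthyl, Cs2CO3, toluene, 70 °C) then closes the same O1–C8a bond with retention at C2 and leads to 14.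

Second, step 2.
- What may go wrong: the aryl metal may attack the ester carbonyl of the glycidate, and the 1-bromobutane formed in the exchange may butylate the arylmagnesium species under copper catalysis.
- Fallback: it sets out from 2 and comes back at 8. It uses an epoxide without a carbonyl group.
  - Aryllithium 4, made from 2 as before, is combined at −78 °C with BF3·OEt2 and commercial (R)-tert-butyldimethylsilyl glycidyl ether to give (2R)-1-[2,4-bis(benzyloxy)-5-bromophenyl]-3-[(tert-butyldimethylsilyl)oxy]propan-2-ol F6.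
  - MOMCl and i-Pr2NEt give {(2R)-3-[2,4-bis(benzyloxy)-5-bromophenyl]-2-(methoxymethoxy)propoxy}(tert-butyl)dimethylsilane F7.
  - Bu4NF gives (2R)-3-[2,4-bis(benzyloxy)-5-bromophenyl]-2-(methoxymethoxy)propan-1-ol F8.
  - Dess–Martin oxidation of F8 gives 8.

Third, step 6.
- What may go wrong: the acid needed for an aliphatic MOM ether may open ring C at the benzylic O1–C2 bond, with loss of configuration at C2, or may attack the electron-rich ring A.
- Fallback: it sets out from 6 and comes back at 15. It replaces the acid-labile acetal with a fluoride-labile one that chelates equally well.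
  - 2-(Trimethylsilyl)ethoxymethyl chloride and i-Pr2NEt give methyl (2R)-3-[2,4-bis(benzyloxy)-5-bromophenyl]-2-{[2-(trimethylsilyl)ethoxy]methoxy}propanoate F9.
  - i-Bu2AlH gives (2R)-3-[2,4-bis(benzyloxy)-5-bromophenyl]-2-{[2-(trimethylsilyl)ethoxy]methoxy}propanal F10.
  - The conditions of step 5 give (2R,3R)-5,7-bis(benzyloxy)-2-[3,4-bis(benzyloxy)phenyl]-3-{[2-(trimethylsilyl)ethoxy]methoxy}chromane F11.
  - Bu4NF in DMPU at 80 °C then frees the C3 hydroxyl of 15 without any acid.

Further compounds
F1 | step 5 | 1,5-bis(benzyloxy)-3-bromo-2-iodobenzene | Ic1c(Br)cc(OCc2ccccc2)cc1OCc1ccccc1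
F2 | step 5 | methyl (2R)-3-[2,4-bis(benzyloxy)-6-bromophenyl]-2-hydroxypropanoate | COC(=O)[C@H](O)Cc1c(Br)cc(OCc2ccccc2)cc1OCc1ccccc1
F3 | step 5 | methyl (2R)-3-[2,4-bis(benzyloxy)-6-bromophenyl]-2-(methoxymethoxy)propanoate | COCO[C@H](Cc1c(Br)cc(OCc2ccccc2)cc1OCc1ccccc1)C(=O)OC
F4 | step 5 | (2R)-3-[2,4-bis(benzyloxy)-6-bromophenyl]-2-(methoxymethoxy)propanal | COCO[C@H](Cc1c(Br)cc(OCc2ccccc2)cc1OCc1ccccc1)C=O
F5 | step 5 | (1R,2R)-1-[3,4-bis(benzyloxy)phenyl]-3-[2,4-bis(benzyloxy)-6-bromophenyl]-2-(methoxymethoxy)propan-1-ol | COCO[C@H](Cc1c(Br)cc(OCc2ccccc2)cc1OCc1ccccc1)[C@H](O)c1ccc(OCc2ccccc2)c(OCc2ccccc2)c1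
F6 | step 2 | (2R)-1-[2,4-bis(benzyloxy)-5-bromophenyl]-3-[(tert-butyldimethylsilyl)oxy]propan-2-ol | CC(C)(C)[Si](C)(C)OC[C@H](O)Cc1cc(Br)c(OCc2ccccc2)cc1OCc1ccccc1
F7 | step 2 | {(2R)-3-[2,4-bis(benzyloxy)-5-bromophenyl]-2-(methoxymethoxy)propoxy}(tert-butyl)dimethylsilane | CC(C)(C)[Si](C)(C)OC[C@H](OCOC)Cc1cc(Br)c(OCc2ccccc2)cc1OCc1ccccc1
F8 | step 2 | (2R)-3-[2,4-bis(benzyloxy)-5-bromophenyl]-2-(methoxymethoxy)propan-1-ol | OC[C@H](OCOC)Cc1cc(Br)c(OCc2ccccc2)cc1OCc1ccccc1
F9 | step 6 | methyl (2R)-3-[2,4-bis(benzyloxy)-5-bromophenyl]-2-{[2-(trimethylsilyl)ethoxy]methoxy}propanoate | C[Si](C)(C)CCOCO[C@H](Cc1cc(Br)c(OCc2ccccc2)cc1OCc1ccccc1)C(=O)OC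
F10 | step 6 | (2R)-3-[2,4-bis(benzyloxy)-5-bromophenyl]-2-{[2-(trimethylsilyl)ethoxy]methoxy}propanal | C[Si](C)(C)CCOCO[C@H](Cc1cc(Br)c(OCc2ccccc2)cc1OCc1ccccc1)C=O
F11 | step 6 | (2R,3R)-5,7-bis(benzyloxy)-2-[3,4-bis(benzyloxy)phenyl]-3-{[2-(trimethylsilyl)ethoxy]methoxy}chromane | C[Si](C)(C)CCOCO[C@@H]1Cc2c(OCc3ccccc3)cc(OCc3ccccc3)cc2O[C@@H]1c1ccc(OCc2ccccc2)c(OCc2ccccc2)c1
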